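## Locants and one assumption

Locants for every compound: ring A is C1–C5, the spiro carbon is C6, ring B is C7–C11. In the target, C1 carries the exocyclic methylene, C2 is the ketone, C3=C4 is the ring alkene with bromine on C4, and C5 carries two methyls. C7 is the CH2 between C6 and C8, C8 is CHBr, C9 is C(CH3)Cl. With these locants the target 17 is (6S,8S,9S)-4,8-dibromo-9-chloro-5,5,9-trimethyl-1-methylidenespiro[5.5]undec-3-en-2-one.

Assumption: the sense of induction of the cinchona amino-thiocarbamate in step 3 cannot be derived for this substrate class. One of the two pseudoenantiomers is taken to lead to 8; which one is to be established on the first run.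

## Analysis of the target

The target is a halogenated spiro[5.5]undecane of the chamigrene family. Ring A is a cross-conjugated cyclohexenone (exocyclic methylene on C1, ketone C2, C3=C4 with bromine on C4, gem-dimethyl C5), and ring B is a cyclohexane with a secondary bromide on C8 and a methyl-bearing tertiary chloride on C9. There are three stereocentres: the quaternary spiro carbon C6 and the vicinal pair C8/C9, in which bromine and chlorine are anti. C6 is stereogenic only because the two arms of each ring differ, and it stands 1,3 to C8 and 1,4 to C9 with no functional group in between; its relation to the halogens is the real stereochemical problem. C1, C6 and C5 are three contiguous carbons without hydrogen, which slows every reaction at C6 and its neighbours. The α-methylene ketone is a strong Michael acceptor, the β-bromoenone is a vinylogous acyl bromide, and the tertiary chloride and secondary bromide eliminate with base and ionise with Lewis acids, so the dienone should appear last and the late steps should be neutral. The plan rests on one feature: the C9–Cl bond lies on the face of ring B that carries C1 (cis-1,4 across ring B) and is anti to the C8–Br bond. An oxygen bridge from C1 to C9, made by anti bromoetherification of a C8=C9 alkene, therefore stores C6, C8 and C9 in one bicyclic unit; if C1 and C5 start as equivalent C(CH3)OH groups, the choice of the bridging carbinol is a desymmetrisation of an achiral compound.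

## Retrosynthetic reasoning

**17 to 16.** The exocyclic C1=CH2 bond is cut back to the tertiary α-ketol 16. C2 is a carbonyl carbon and C6 is quaternary, so only the methyl group can lose hydrogen and no regiochemistry has to be controlled. The dienone is the most fragile part of 17, so this is the last step. The forward reaction must be a neutral dehydration that does not pass through a cation at C1.

**16 to 15.** The C9–Cl bond and the C1 hydroxyl are traced to the C1–O–C9 ether of 15. The oxygen already sits on the face of C9 where chlorine is wanted. In the forward sense the C9–O bond ionises with help from the antiperiplanar bromine on C8, and a chloride ion opens the bromonium ion at C9 on the face the oxygen left, which is retention. The C1–O bond is spared because a cation at C1 would sit next to the C2 carbonyl; this is why the ketone is installed before the ether is opened.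

**15 to 14, 13 and 12.** The C2 carbonyl is cut back to the allylic CH2 of vinyl bromide 14. C5 is quaternary, so C2 is the only allylic position with hydrogen. The C4–Br bond and the C3=C4 alkene come from ketone 12 through hydrazone 13. For the same reason, 12 can lose a proton only towards C3 and one vinyl bromide results.

**12 to 11, 10, 9 and 8.** One C5–CH3 bond and the C4 oxygen are cut together. Forward, the spare carbinol of 8 is dehydrated to alkene 9 and epoxidised to 10, and a Lewis acidic methyl donor delivers methyl to the tertiary epoxide carbon to give 11, which is oxidised to 12. The carbinol not used for the bridge is thus not waste: it supplies the gem-dimethyl group and the neighbouring oxygen that becomes the vinyl bromide.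

**8 to 7.** This is the key disconnection: the C9–O and C8–Br bonds are cut to give diol 7. Compound 7 is achiral, with a mirror plane through C3, C6 and ring B that exchanges the two carbinols. Forward, a chiral catalyst and an electrophilic bromine source must brominate one face of the C8=C9 alkene, and the carbinol on the other face must close at the tertiary carbon. One event then fixes C6, C8 and C9.

**7 to 5 and 6.** The two C–CH3 bonds at C1 and C5 are cut to dione 5 and two molecules of methyllithium 6, one for each carbonyl. "Cis" alone does not define the diol: two achiral cis-diols exist, differing in whether the hydroxyls face C7 or C11. Compound 7 is the one with both hydroxyls on the face of ring A that carries C7, and it has to be separated from the other.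

**5 to 1, 2 and 3.** Ring B is cut at C6–C7 and C10–C11 (Diels–Alder) and at the C6–C11 bond (Knoevenagel). Forward, 1 and formaldehyde 2 give the methylidene dione 4, which isoprene 3 takes up with the methyl 1,4 to the spiro carbon. C6 is not yet stereogenic in 5, so nothing has to be controlled there.

## Alternatives that were turned down

Alternative 1: The disconnection is the C6–C1 bond. A para-substituted phenol with a gem-dimethyl, silyloxy and terminal alkyne chain, 4-[3-(tert-butyldimethylsilyloxy)-2-methylhept-6-yn-2-yl]phenol A1, would be treated with Ph3PAuNTf2, a cationic phosphine complex of monovalent gold. The para carbon attacks the internal alkyne carbon in a 6-exo-dig ipso closure, giving the spiro cyclohexa-2,5-dienone A2.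
- For it: ring A arrives almost complete in one step, with exocyclic methylene, gem-dimethyl and the C4 oxygen in place. No epoxide methylation and no late dehydration are needed. On ring A it is stronger than the chosen route.
- Against it: in A2 the spiro carbon is not stereogenic, because ring B is a symmetric dienone. C6, C8 and C9 must all be set later, relative to a single carbinol on the far side of a quaternary carbon. That carbinol must be made enantiopure only to be oxidised away.
- Ring B of A2 still needs methyl addition at C9, saturation of one enone arm, and chlorine and bromine placed anti on defined faces. No element of A2 controls any of this.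
- Comparison: the chosen route spends more steps on ring A, but it sets the three stereocentres in one step from 7.

Alternative 2: The disconnection is ring B at C6–C11 and C7=C8. A chiral primary amine of the cinchona type would form the enamine of 3-bromo-2,2-dimethylcyclohex-3-ene-1-carbaldehyde A3 and add it to methyl vinyl ketone A4. Aldol condensation then closes ring B to the spiro cyclohexenone A5.
- For it: the catalyst sets the absolute configuration of C6 directly, with vinyl bromide and gem-dimethyl already in ring A. Here it equals the chosen route for C6 and avoids the ring A work after the key step.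
- Against it: the enamine carbon lies next to the CMe2 group, so the Michael step must build a quaternary carbon beside a quaternary carbon. Low rate and weak facial discrimination are to be expected.
- In A5, C9 is an enone carbonyl. Methyl addition, alkene transposition and an anti bromochlorination must follow, and the face of halogenation is left to a remote spiro centre. Ring A still needs oxidation at C2 and methylenation at C1.
- Comparison: it solves C6 alone, whereas the ether of 8 ties C8 and C9 to C6.

Alternative 3: The disconnection is the C5–C6 bond and ring A. (Z)-γ-Bisabolene A6 would be treated with a vanadium-dependent bromoperoxidase, a peroxide oxidant and a bromide salt. A bromonium ion on the terminal alkene is attacked by the tetrasubstituted alkene, and proton loss from the methyl gives the bromochamigrene A7.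
- For it: the whole carbon skeleton, the gem-dimethyl group, the exocyclic methylene and the spiro centre come from a C15 hydrocarbon in one step. In step economy it is clearly stronger than the chosen route.
- Against it: A6 has three alkenes open to electrophilic bromine, and the enzyme's control of site and of the configuration at C6 cannot be argued from structure.
- A7 carries bromine on an sp3 carbon. Turning it into the vinylic bromide of a β-bromoenone needs a dehydrogenation across C3–C4 with bromine retained, for which there is no direct reaction.
- The ring B alkene of A7 must still be bromochlorinated with no control of face.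
- Comparison: the chosen route is longer, but each stereocentre has a stated origin.

Key step: step 3

## Route

Step 1
Reactants: 1 cyclohexane-1,3-dione; 2 formaldehyde (37% aqueous solution); 3 isoprene
Product: 5 9-methylspiro[5.5]undec-8-ene-1,5-dione, via 2-methylidenecyclohexane-1,3-dione 4 (not isolated)
Conditions: 37% aq. CH2O, piperidine (cat.), AcOH (cat.), isoprene (5 equiv), 1,4-dioxane, sealed tube, 100 °C
Reagents that add atoms: none
Why: Knoevenagel condensation gives the doubly activated alkene 4, which isoprene traps in a Diels–Alder reaction; the diene terminus next to the methyl-bearing carbon bonds to the CH2 of 4, so the methyl ends 1,4 to the new quaternary carbon ("para" orientation). The Michael adduct of 4 with a second molecule of 1 forms reversibly and feeds 4 back at this temperature; no stereocentre is formed because C6 is not stereogenic in 5.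

Step 2
Reactants: 5 9-methylspiro[5.5]undec-8-ene-1,5-dione; 6 methyllithium
Product: 7 cis-1,5,9-trimethylspiro[5.5]undec-8-ene-1,5-diol (both hydroxyls on the face of ring A that carries C7; achiral)
Conditions: MeLi (4 equiv), CeCl3 (anhydrous, 4 equiv), THF, −78 °C; aq. NH4Cl; chromatography on AgNO3-impregnated silica
Reagents that add atoms: methyllithium (second equivalent of 6), [Li]C
Why: Twofold organocerium 1,2-addition in one flask: each of the two carbonyls of 5 takes one methyl group from one molecule of 6, delivered as the reagent formed from MeLi and CeCl3, which adds to hindered carbonyls without enolisation and holds the first β-keto alkoxide as a covalent cerium chelate, so that retro-aldol opening is suppressed before the second methyl arrives. The chelate places that oxygen axial and steers the second methyl to the equatorial direction, so a cis-diol should predominate over the trans-diol. No bias is expected between the two cis-diols, so 7 is separated from its C6 epimer by chromatography.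

Step 3
Reactants: 7 cis-1,5,9-trimethylspiro[5.5]undec-8-ene-1,5-diol
Product: 8 8-bromo-1,9-epoxy-1,5,9-trimethylspiro[5.5]undecan-5-ol (oxygen bridge from C1 to C9 on the face of ring B that carries C1; bromine on C8 on the opposite face, anti to the C9–O bond; C5 hydroxyl cis to the C1 oxygen on ring A; C6, C8, C9 as in 17)
Conditions: O-(quinin-9-yl) or O-(quinidin-9-yl) N-(2,4-dimethoxyphenyl)thiocarbamate (10 mol %, the one pseudoenantiomer that leads to 8), NBS (1.1 equiv), CHCl3–PhMe (1:1), −60 °C, dark
Reagents that add atoms: N-bromosuccinimide, O=C1CCC(=O)N1Br
Why: Proposed new method: the thiocarbamate sulfur takes bromine from NBS while the quinuclidine nitrogen holds a carbinol by hydrogen bonding, so a bromonium ion is delivered to one enantiotopic face of the C8=C9 alkene; the hydroxyl on the other face, the one on C1, then opens it anti at the tertiary carbon C9. The closest known reaction type is the amino-thiocarbamate/NBS enantioselective desymmetrising bromoetherification of prochiral alkenyl diols, combined with the racemic bridged haloether closure of the α-terpineol-to-cineole kind; new here is the enantioselective bridged closure from tertiary carbinols onto a ring alkene. One ring is closed, the oxane O–C1–C6–C7–C8–C9 (equally O–C1–C6–C11–C10–C9), in a six-membered Markovnikov closure that is 6-endo through C7 and turns ring B into the boat of a 2-oxabicyclo[2.2.2]octane. C8 is set by the catalyst through the face of bromine delivery, C9 follows from anti opening of the bromonium ion, and C6 becomes stereogenic because only the carbinol opposite to bromine can close, so the choice of face is also the choice between the enantiotopic carbinols. The step needs enantioface selection (catalyst), attack at C9 rather than C8 (the tertiary end of the trisubstituted bromonium ion carries the charge, and closure at C8 would leave a tertiary bromide in a 6-oxabicyclo[3.2.1]octane), and ring closure ahead of capture by succinimide or water (intramolecular delivery, anhydrous medium, low temperature). The cost is conformational: for the C1 oxygen to reach C9, ring A must place the C1 and C5 methyls both axial, which slows the closure.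

Step 4
Reactants: 8 8-bromo-1,9-epoxy-1,5,9-trimethylspiro[5.5]undecan-5-ol
Product: 9 8-bromo-1,9-epoxy-1,5,9-trimethylspiro[5.5]undec-4-ene (C1, C6, C8, C9 as in 8)
Conditions: Burgess reagent (MeO2CN−SO2N+Et3), PhMe, 70 °C
Reagents that add atoms: none
Why: Burgess dehydration: the sulfamate ester of the tertiary carbinol collapses by syn elimination without a free cation next to the quaternary C6. Loss of a C4 hydrogen gives the more substituted ring alkene and relieves the 1,3-diaxial contact of the C1 and C5 methyls.

Step 5
Reactants: 9 8-bromo-1,9-epoxy-1,5,9-trimethylspiro[5.5]undec-4-ene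
Product: 10 8-bromo-1,9:4,5-diepoxy-1,5,9-trimethylspiro[5.5]undecane (oxirane on C4–C5, face not defined; other centres as in 8)
Conditions: mCPBA, NaHCO3, CH2Cl2, 0 °C
Reagents that add atoms: meta-chloroperoxybenzoic acid, OOC(=O)c1cccc(Cl)c1
Why: Prilezhaev epoxidation of the only alkene; the ether and the secondary bromide are inert to the peracid. The face of attack is of no consequence because C4 and C5 lose their configuration by step 7.

Step 6
Reactants: 10 8-bromo-1,9:4,5-diepoxy-1,5,9-trimethylspiro[5.5]undecane
Product: 11 8-bromo-1,9-epoxy-1,5,5,9-tetramethylspiro[5.5]undecan-4-ol (C4 not defined; other centres as in 8)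
Conditions: Me3Al (3 equiv), CH2Cl2–hexane, −78 → 0 °C; aq. potassium sodium tartrate
Reagents that add atoms: trimethylaluminium, C[Al](C)C
Why: Lewis-acid-assisted epoxide opening by trimethylaluminium: aluminium on the epoxide oxygen loosens the bond to the tertiary carbon C5, and a second molecule of Me3Al transfers methyl there with inversion. C5 becomes the gem-dimethyl carbon, and the C4 carbinol is oxidised next, so its configuration does not matter.

Step 7
Reactants: 11 8-bromo-1,9-epoxy-1,5,5,9-tetramethylspiro[5.5]undecan-4-ol
Product: 12 8-bromo-1,9-epoxy-1,5,5,9-tetramethylspiro[5.5]undecan-4-one (C1, C6, C8, C9 as in 8)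
Conditions: Dess–Martin periodinane, NaHCO3, CH2Cl2, rt
Reagents that add atoms: none
Why: Dess–Martin oxidation of a hindered secondary alcohol under buffered, non-basic conditions; no epimerisable centre is adjacent and both C4 epimers of 11 converge.

Step 8
Reactants: 12 8-bromo-1,9-epoxy-1,5,5,9-tetramethylspiro[5.5]undecan-4-one
Product: 13 hydrazone of 12 at C4 (other centres as in 8)
Conditions: N2H4·H2O, Et3N, EtOH, 80 °C
Reagents that add atoms: hydrazine, NN
Why: Hydrazone formation; the ketone is flanked by a quaternary carbon and needs heat. The secondary bromide sits on the rigid bicycle next to the fully substituted C9, where backside substitution is hindered and no antiperiplanar hydrogen is available for elimination.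

Step 9
Reactants: 13 hydrazone of 12
Product: 14 4,8-dibromo-1,9-epoxy-1,5,5,9-tetramethylspiro[5.5]undec-3-ene (C1, C6, C8, C9 as in 8)
Conditions: NBS (2.2 equiv), pyridine, CH2Cl2, −10 °C → rt
Reagents that add atoms: N-bromosuccinimide, O=C1CCC(=O)N1Br
Why: Barton-type vinyl halide synthesis with bromine as the halogen: NBS oxidises the hydrazone to the diazo compound and brominates it to the α-bromo diazonium ion; after loss of N2 the α-bromo cation loses the C3 proton, the only one available because C5 is quaternary. Bromine stabilises the cation and pyridine takes the proton before a methyl shift from C5 can compete.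

Step 10
Reactants: 14 4,8-dibromo-1,9-epoxy-1,5,5,9-tetramethylspiro[5.5]undec-3-ene
Product: 15 4,8-dibromo-1,9-epoxy-1,5,5,9-tetramethylspiro[5.5]undec-3-en-2-one (C1, C6, C8, C9 as in 8)
Conditions: CrO3 (15 equiv), 3,5-dimethylpyrazole (15 equiv), CH2Cl2, −20 °C
Reagents that add atoms: chromium trioxide, O=[Cr](=O)=O
Why: Allylic oxidation with the CrO3–3,5-dimethylpyrazole complex (hexavalent chromium): C2 is the only allylic position that bears hydrogen, since C5 is quaternary, so the enone can form in one place only. The ether, the alkyl bromide and the vinyl bromide are stable to the reagent.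

Step 11
Reactants: 15 4,8-dibromo-1,9-epoxy-1,5,5,9-tetramethylspiro[5.5]undec-3-en-2-one
Product: 16 4,8-dibromo-9-chloro-1-hydroxy-1,5,5,9-tetramethylspiro[5.5]undec-3-en-2-one (C6, C8, C9 as in 17; C1 as in 8)
Conditions: BCl3 (2.2 equiv), CH2Cl2, −78 → −30 °C; aq. NaHCO3
Reagents that add atoms: boron trichloride, ClB(Cl)Cl
Why: Lewis acid cleavage of a tertiary ether with neighbouring-group participation: BCl3 on the bridge oxygen ionises the C9–O bond with help from the antiperiplanar bromine on C8, and chloride opens the bromonium ion at the tertiary carbon C9 from the face the oxygen left, which is retention at C9 and leaves C8 untouched. The C1–O bond does not ionise because the cation would sit next to the C2 carbonyl; aqueous work-up frees the C1 hydroxyl.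

Step 12
Reactants: 16 4,8-dibromo-9-chloro-1-hydroxy-1,5,5,9-tetramethylspiro[5.5]undec-3-en-2-one
Product: 17 (6S,8S,9S)-4,8-dibromo-9-chloro-5,5,9-trimethyl-1-methylidenespiro[5.5]undec-3-en-2-one (target)
Conditions: Burgess reagent (MeO2CN−SO2N+Et3), PhH, 50 °C
Reagents that add atoms: none
Why: Burgess dehydration of the tertiary α-ketol: C2 is a carbonyl carbon and C6 is quaternary, so only the methyl group can give up hydrogen and the exocyclic methylene is the sole possible alkene. Neutral, base-free conditions spare the tertiary chloride and the dienone, which is formed last.

## Compound list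

1 | cyclohexane-1,3-dione | O=C1CCCC(=O)C1 | starting material
2 | formaldehyde | C=O | starting material
3 | isoprene | CC(=C)C=C | starting material
4 | 2-methylidenecyclohexane-1,3-dione | C=C1C(=O)CCCC1=O | intermediate (not isolated)
5 | 9-methylspiro[5.5]undec-8-ene-1,5-dione | O=C1CCCC(=O)C12CCC(C)=CC2 | intermediate
6 | methyllithium | [Li]C | starting material
7 | cis-1,5,9-trimethylspiro[5.5]undec-8-ene-1,5-diol, hydroxyls on the face of ring A that carries C7 | C[C@]1(O)CCC[C@@](C)(O)[C@]12CCC(C)=CC2 | intermediate
8 | 8-bromo-1,9-epoxy-1,5,9-trimethylspiro[5.5]undecan-5-ol | C[C@]1(O3)CCC[C@@](C)(O)[C@]12CC[C@@]3(C)[C@@H](Br)C2 | intermediate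
9 | 8-bromo-1,9-epoxy-1,5,9-trimethylspiro[5.5]undec-4-ene | C[C@]1(O3)CCC=C(C)[C@]12CC[C@@]3(C)[C@@H](Br)C2 | intermediate
10 | 8-bromo-1,9:4,5-diepoxy-1,5,9-trimethylspiro[5.5]undecane (C4, C5 not defined) | C[C@]1(O3)CCC4OC4(C)[C@]12CC[C@@]3(C)[C@@H](Br)C2 | intermediate
11 | 8-bromo-1,9-epoxy-1,5,5,9-tetramethylspiro[5.5]undecan-4-ol (C4 not defined) | C[C@]1(O3)CCC(O)C(C)(C)[C@]12CC[C@@]3(C)[C@@H](Br)C2 | intermediate
12 | 8-bromo-1,9-epoxy-1,5,5,9-tetramethylspiro[5.5]undecan-4-one | C[C@]1(O3)CCC(=O)C(C)(C)[C@]12CC[C@@]3(C)[C@@H](Br)C2 | intermediate
13 | hydrazone of 12 | C[C@]1(O3)CCC(=NN)C(C)(C)[C@]12CC[C@@]3(C)[C@@H](Br)C2 | intermediate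
14 | 4,8-dibromo-1,9-epoxy-1,5,5,9-tetramethylspiro[5.5]undec-3-ene | C[C@]1(O3)CC=C(Br)C(C)(C)[C@]12CC[C@@]3(C)[C@@H](Br)C2 | intermediate
15 | 4,8-dibromo-1,9-epoxy-1,5,5,9-tetramethylspiro[5.5]undec-3-en-2-one | C[C@]1(O3)C(=O)C=C(Br)C(C)(C)[C@]12CC[C@@]3(C)[C@@H](Br)C2 | intermediate
16 | 4,8-dibromo-9-chloro-1-hydroxy-1,5,5,9-tetramethylspiro[5.5]undec-3-en-2-one | C[C@]1(O)C(=O)C=C(Br)C(C)(C)[C@]12CC[C@](C)(Cl)[C@@H](Br)C2 | intermediate
17 | (6S,8S,9S)-4,8-dibromo-9-chloro-5,5,9-trimethyl-1-methylidenespiro[5.5]undec-3-en-2-one | C=C1C(=O)C=C(Br)C(C)(C)[C@]12CC[C@](C)(Cl)[C@@H](Br)C2 | target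

## Step count and the steps least certain to work

Total step count: 12. Longest linear sequence: 12 steps (from 1 to 17).

**Step 3 (key step, bears the label "Proposed new method:").** Enantioface discrimination may be weak, because the catalyst class was developed for less hindered carbinols and not for a ring alkene flanked by tertiary alcohols. The closure is also slowed by the diaxial methyls, which gives capture of the bromonium ion by succinimide or adventitious water, or allylic bromination, time to compete. The fallback sets out from 7 and uses known chemistry. NBS alone in CH2Cl2 at 0 °C gives racemic 8 by the bridged bromoetherification known from terpineol-type hydroxy alkenes, and the enantiomers are separated by preparative chromatography on a chiral stationary phase. The unwanted enantiomer of 8 F1 is returned to 7 with zinc in acetic acid (reductive elimination of the β-bromo ether) and recycled. The fallback comes back to the route at 8.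

**Step 6.** Methyl transfer must take place at a tertiary carbon that lies next to the quaternary C6. A hydride shift from C4 (semipinacol pathway to a ketone without the second methyl) may outrun it, and the Lewis acid may also open the bromo ether. The fallback sets out from 9 and avoids the Lewis acid. Hydroboration (BH3·THF, then NaBO3·4H2O) gives the C4 alcohol F2, and Dess–Martin oxidation gives the ketone F3. Dehydrogenation with IBX in DMSO at 70 °C gives the enone F4; in the ring only C2=C3 can form because C6 has no hydrogen. Deprotonation with LiN(iPr)2 at the only acidic position, C5, and methyl iodide give the gem-dimethyl enone F5. Conjugate reduction with [(Ph3P)CuH]6 comes back to the route at 12.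

**Step 10.** Hydrogen abstraction at C2 may be too slow: the alkene is deactivated by bromine and C2 lies next to the fully substituted C1, so the substrate may be recovered or degrade under the large excess of oxidant. The fallback sets out from 12 and brings the C2 oxygen in by conjugate addition instead of C–H oxidation. IBX gives the enone F5. Copper-catalysed conjugate borylation (B2pin2, CuCl, NaOtBu, MeOH, THF) gives the β-boryl ketone F6, which NaBO3·4H2O oxidises to the β-hydroxy ketone F7. Silylation (TBSOTf, 2,6-lutidine) gives the silyl ether F8. Hydrazine hydrate gives the hydrazone F9, and NBS in pyridine gives the vinyl bromide F10. HF·pyridine frees the allylic alcohol F11, and Dess–Martin oxidation comes back to the route at 15.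

**Step 11.** The bromonium ion or tertiary cation at C9 may lose a proton instead of taking chloride, giving allylic bromides. BCl3 may also rest on the enone carbonyl without opening the ether, or exchange the vinylogous acyl bromide at C4 for chloride. The fallback sets out from 14 and changes the order, so the ether is opened before the enone exists. BCl3 in CH2Cl2 at −78 °C gives the chloro alcohol F12. The price is that the C1–O bond is no longer protected by a neighbouring carbonyl. Oxidation of F12 with CrO3 and 3,5-dimethylpyrazole then comes back to the route at 16.

**Step 2.** The share of 7 among the three diastereomeric diols may be low, its separation from the other cis-diol may be tedious, and the mono-adduct may open by retro-aldol cleavage if the cerium reagent is not fully formed. The fallback sets out from 5 with step 2 run unchanged and adds a recycling loop. The cis-diol epimeric at C6 F13 is treated with Co(salen)Cl (cat.) and PhSiH3. This hydrogen-atom-transfer isomerisation moves the ring B double bond between C8=C9 and C9=C10 through the tertiary C9 radical and thereby interconverts F13 and 7. Renewed separation comes back to the route at 7.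

**Step 4.** The sulfamate may lose a methyl hydrogen instead of a C4 hydrogen, because the leaving group is equatorial and no ring hydrogen is antiperiplanar to it. The fallback sets out from 8: the exocyclic alkene F14 formed in that case is isomerised with the same cobalt hydride system (Co(salen)Cl, PhSiH3) to the more substituted ring alkene and comes back to the route at 9.

## Further compounds

F1 | step 3 | enantiomer of 8 | C[C@@]1(O3)CCC[C@](C)(O)[C@@]12CC[C@]3(C)[C@H](Br)C2
F2 | step 6 | 8-bromo-1,9-epoxy-1,5,9-trimethylspiro[5.5]undecan-4-ol (C4, C5 not defined) | C[C@]1(O3)CCC(O)C(C)[C@]12CC[C@@]3(C)[C@@H](Br)C2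
F3 | step 6 | 8-bromo-1,9-epoxy-1,5,9-trimethylspiro[5.5]undecan-4-one (C5 not defined) | C[C@]1(O3)CCC(=O)C(C)[C@]12CC[C@@]3(C)[C@@H](Br)C2
F4 | step 6 | 8-bromo-1,9-epoxy-1,5,9-trimethylspiro[5.5]undec-2-en-4-one (C5 not defined) | C[C@]1(O3)C=CC(=O)C(C)[C@]12CC[C@@]3(C)[C@@H](Br)C2
F5 | step 6 | 8-bromo-1,9-epoxy-1,5,5,9-tetramethylspiro[5.5]undec-2-en-4-one | C[C@]1(O3)C=CC(=O)C(C)(C)[C@]12CC[C@@]3(C)[C@@H](Br)C2
F6 | step 10 | 8-bromo-1,9-epoxy-1,5,5,9-tetramethyl-2-(4,4,5,5-tetramethyl-1,3,2-dioxaborolan-2-yl)spiro[5.5]undecan-4-one (C2 not defined) | C[C@]1(O3)C(B4OC(C)(C)C(C)(C)O4)CC(=O)C(C)(C)[C@]12CC[C@@]3(C)[C@@H](Br)C2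
F7 | step 10 | 8-bromo-1,9-epoxy-2-hydroxy-1,5,5,9-tetramethylspiro[5.5]undecan-4-one (C2 not defined) | C[C@]1(O3)C(O)CC(=O)C(C)(C)[C@]12CC[C@@]3(C)[C@@H](Br)C2
F8 | step 10 | tert-butyldimethylsilyl ether of F7 | C[C@]1(O3)C(O[Si](C)(C)C(C)(C)C)CC(=O)C(C)(C)[C@]12CC[C@@]3(C)[C@@H](Br)C2
F9 | step 10 | hydrazone of F8 | C[C@]1(O3)C(O[Si](C)(C)C(C)(C)C)CC(=NN)C(C)(C)[C@]12CC[C@@]3(C)[C@@H](Br)C2
F10 | step 10 | 4,8-dibromo-2-(tert-butyldimethylsilyloxy)-1,9-epoxy-1,5,5,9-tetramethylspiro[5.5]undec-3-ene | C[C@]1(O3)C(O[Si](C)(C)C(C)(C)C)C=C(Br)C(C)(C)[C@]12CC[C@@]3(C)[C@@H](Br)C2
F11 | step 10 | 4,8-dibromo-1,9-epoxy-1,5,5,9-tetramethylspiro[5.5]undec-3-en-2-ol (C2 not defined) | C[C@]1(O3)C(O)C=C(Br)C(C)(C)[C@]12CC[C@@]3(C)[C@@H](Br)C2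
F12 | step 11 | 4,8-dibromo-9-chloro-1,5,5,9-tetramethylspiro[5.5]undec-3-en-1-ol | C[C@]1(O)CC=C(Br)C(C)(C)[C@]12CC[C@](C)(Cl)[C@@H](Br)C2
F13 | step 2 | cis-1,5,9-trimethylspiro[5.5]undec-8-ene-1,5-diol, hydroxyls on the face of ring A that carries C11 | C[C@]1(O)CCC[C@@](C)(O)[C@@]12CCC(C)=CC2
F14 | step 4 | 8-bromo-1,9-epoxy-1,9-dimethyl-5-methylidenespiro[5.5]undecane | C[C@]1(O3)CCCC(=C)[C@]12CC[C@@]3(C)[C@@H](Br)C2
A1 | alternative 1 | 4-[3-(tert-butyldimethylsilyloxy)-2-methylhept-6-yn-2-yl]phenol | Oc1ccc(cc1)C(C)(C)[C@@H](O[Si](C)(C)C(C)(C)C)CCC#C
A2 | alternative 1 | 4-(tert-butyldimethylsilyloxy)-5,5-dimethyl-1-methylidenespiro[5.5]undeca-7,10-dien-9-one | C=C1CC[C@H](O[Si](C)(C)C(C)(C)C)C(C)(C)C12C=CC(=O)C=C2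
A3 | alternative 2 | 3-bromo-2,2-dimethylcyclohex-3-ene-1-carbaldehyde | O=CC1CCC=C(Br)C1(C)C
A4 | alternative 2 | methyl vinyl ketone | CC(=O)C=C
A5 | alternative 2 | 2-bromo-1,1-dimethylspiro[5.5]undeca-2,7-dien-9-one | C1CC=C(Br)C(C)(C)[C@]12CCC(=O)C=C2
A6 | alternative 3 | (Z)-γ-bisabolene | CC1=CC/C(CC1)=C(/C)CCC=C(C)C
A7 | alternative 3 | 4-bromo-5,5,9-trimethyl-1-methylidenespiro[5.5]undec-8-ene | C=C1CC[C@H](Br)C(C)(C)[C@]12CCC(C)=CC2
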